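**Retrosynthetic overview** (side chain numbered C1'–C13' outward from chromene C2)

1. Target ⇒ skipped enyne pivalate: the last step is a hydroxyl-directed trans-reduction of the propargylic alcohol to the 6'E alkene, which also removes the pivalate.
2. Enyne ⇒ C5'–C6' sp3–sp coupling of a chromene allylic bromide with (S)-dehydrolinalool; the alkynol ⇒ epoxy chloride ⇒ Sharpless epoxidation of geraniol (sets the C8'–O stereocenter).
3. Allylic bromide ⇒ E-selective allylic oxidation of the (2S)-chromenyl pivalate.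
4. Key step: (2S)-chromene ⇒ 2-geranyl-6-methyl-1,4-benzoquinone by a catalytic enantioselective quinone-to-chromenol cycloisomerization that forms the C2–O bond; quinone ⇒ o-cresol + geranyl bromide.
5. Ring order: the benzene ring is bought; the pyran ring is the only ring made and is closed in step 3, before the chain is extended.

Assumption: the (R)-antipode of the phosphoric acid catalyst is taken to give the 2S chromene; both antipodes are commercial, and one test run fixes which is used.

**Route**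

Step 1
Reactants: 1 2-methylphenol (o-cresol); 2 (2E)-1-bromo-3,7-dimethylocta-2,6-diene (geranyl bromide)
Product: 4 2-[(2E)-3,7-dimethylocta-2,6-dien-1-yl]-6-methylphenol, via sodium 2-methylphenolate 3 (not isolated)
Conditions: 1 (3 equiv), NaH (3 equiv), toluene, 0 °C to rt; then 2 (1 equiv), rt to 50 °C
Reagents that add atoms: none
Why: Ortho-selective C-allylation of a sodium phenolate in a non-polar solvent: the contact ion pair shields oxygen and the bromide is attacked by SN2 from the only free ortho carbon, so the 2E geometry is kept and the 2,6-pattern is fixed.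

Step 2
Reactants: 4 2-[(2E)-3,7-dimethylocta-2,6-dien-1-yl]-6-methylphenol
Product: 5 2-[(2E)-3,7-dimethylocta-2,6-dien-1-yl]-6-methylcyclohexa-2,5-diene-1,4-dione
Conditions: Co(salen) (C16H14CoN2O2, divalent cobalt, 10 mol%), O2 (1 atm), DMF, rt
Reagents that add atoms: dioxygen, O=O
Why: Salcomine-type aerobic phenol oxidation: the phenoxyl radical is oxygenated at the free para carbon and loss of water gives the para-quinone; both ortho positions are blocked and the isolated alkenes are inert.

Step 3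
Reactants: 5 2-[(2E)-3,7-dimethylocta-2,6-dien-1-yl]-6-methylcyclohexa-2,5-diene-1,4-dione
Product: 8 (2S)-2,8-dimethyl-2-(4-methylpent-3-en-1-yl)-2H-chromen-6-yl 2,2-dimethylpropanoate, via ortho-quinone methide 6 (not isolated), via (2S)-chromenol 7 (not isolated)
Conditions: (R)-TRIP [(R)-3,3'-bis(2,4,6-triisopropylphenyl)-1,1'-binaphthyl-2,2'-diyl hydrogen phosphate] (10 mol%), toluene, 4 Å MS, 40 °C, dark, Ar, to full conversion; then Et3N, PivCl, DMAP (cat.), 0 °C to rt
Reagents that add atoms: pivaloyl chloride, CC(C)(C)C(Cl)=O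
Why: Proposed new method: the chiral phosphoric acid acts as a bifunctional proton shuttle that moves the doubly activated C1'–H (allylic and vinylogously alpha to the C4 carbonyl) to O4, generating the (Z)-ortho-quinone methide 6 while still hydrogen-bonded to the adjacent C1 carbonyl, so the fast oxa-6π electrocyclization that forms the C2–O bond happens inside the chiral pocket, which differentiates the two helical transition states (methyl versus homoprenyl toward the 3,3'-aryl wall) and sets C2 as S; the uncatalysed isomerization is negligible at 40 °C, so no racemic background competes; the closest known reactions are the racemic pyridine- or heat-induced isomerization of prenylquinones to chromenols and chiral phosphoric acid catalysed 6π aza-electrocyclizations and additions to ortho-quinone methides; the one-pot pivaloylation (acyl substitution) masks the air-sensitive phenol.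

Step 4
Reactants: 8 (2S)-2,8-dimethyl-2-(4-methylpent-3-en-1-yl)-2H-chromen-6-yl 2,2-dimethylpropanoate
Product: 9 (2S)-2-[(3E)-5-hydroxy-4-methylpent-3-en-1-yl]-2,8-dimethyl-2H-chromen-6-yl 2,2-dimethylpropanoate
Conditions: SeO2 (0.3 equiv), t-BuOOH (3 equiv), salicylic acid (0.1 equiv), CH2Cl2, 0 °C to rt
Reagents that add atoms: selenium dioxide, O=[Se]=O (transfers the oxygen); tert-butyl hydroperoxide, CC(C)(C)OO (stoichiometric oxygen source)
Why: Sharpless-type catalytic SeO2 allylic oxidation (ene reaction then [2,3]-sigmatropic shift) oxidizes the E-methyl of the gem-dimethyl alkene and gives the E-allylic alcohol; the chromene C3=C4 has no allylic hydrogen (C2 is quaternary) and the pivalate protects the phenol.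

Step 5
Reactants: 9 (2S)-2-[(3E)-5-hydroxy-4-methylpent-3-en-1-yl]-2,8-dimethyl-2H-chromen-6-yl 2,2-dimethylpropanoate
Product: 10 (2S)-2-[(3E)-5-bromo-4-methylpent-3-en-1-yl]-2,8-dimethyl-2H-chromen-6-yl 2,2-dimethylpropanoate
Conditions: CBr4, PPh3, CH2Cl2, 0 °C
Reagents that add atoms: tetrabromomethane, BrC(Br)(Br)Br
Why: Appel bromination of the primary allylic alcohol under neutral conditions (SN2 at carbon) leaves the E-alkene, the chromene and the aryl ester untouched.

Step 6
Reactants: 11 (2E)-3,7-dimethylocta-2,6-dien-1-ol (geraniol)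
Product: 12 [(2S,3S)-3-methyl-3-(4-methylpent-3-en-1-yl)oxiran-2-yl]methanol
Conditions: Ti(OiPr)4 (5 mol%), L-(+)-diethyl tartrate (7.5 mol%), t-BuOOH, 4 Å MS, CH2Cl2, −20 °C
Reagents that add atoms: tert-butyl hydroperoxide, CC(C)(C)OO
Why: Sharpless asymmetric epoxidation: the titanium tartrate complex binds the allylic hydroxyl and delivers oxygen to one face of the 2,3-alkene only (L-tartrate gives 2S,3S, typically above 90% ee), forming the C–O bond of the future C8' carbinol; the remote alkene is not epoxidized.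

Step 7
Reactants: 12 [(2S,3S)-3-methyl-3-(4-methylpent-3-en-1-yl)oxiran-2-yl]methanol
Product: 13 (2S,3R)-3-(chloromethyl)-2-methyl-2-(4-methylpent-3-en-1-yl)oxirane
Conditions: PPh3, CCl4, NaHCO3 (cat.), reflux
Reagents that add atoms: tetrachloromethane, ClC(Cl)(Cl)Cl
Why: Appel chlorination of the primary alcohol, buffered so the acid-sensitive epoxide survives; no stereocenter is touched (the 3R label results only from the changed priority of CH2Cl).

Step 8
Reactants: 13 (2S,3R)-3-(chloromethyl)-2-methyl-2-(4-methylpent-3-en-1-yl)oxirane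
Product: 15 (3S)-3,7-dimethyloct-6-en-1-yn-3-ol, via dilithium alkynide alkoxide 14 (not isolated)
Conditions: n-BuLi (3.2 equiv), THF, −40 to −20 °C; then H2O
Reagents that add atoms: none
Why: Base-induced double elimination of a 2,3-epoxy chloride (Takano–Yadav propargylic alcohol synthesis): metalation next to chlorine opens the epoxide at the CH–O bond and a second dehydrochlorination gives the alkyne; the quaternary C–O bond is never broken, so the carbinol stays S.

Step 9
Reactants: 10 (2S)-2-[(3E)-5-bromo-4-methylpent-3-en-1-yl]-2,8-dimethyl-2H-chromen-6-yl 2,2-dimethylpropanoate; 15 (3S)-3,7-dimethyloct-6-en-1-yn-3-ol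
Product: 16 (2S)-2-[(3E,8S)-8-hydroxy-4,8,12-trimethyltrideca-3,11-dien-6-yn-1-yl]-2,8-dimethyl-2H-chromen-6-yl 2,2-dimethylpropanoate
Conditions: CuI (10 mol%), K2CO3 (1.5 equiv), n-Bu4NBr (10 mol%), DMF, rt
Reagents that add atoms: none
Why: Copper-catalysed allylic substitution by a terminal alkyne under solid–liquid phase-transfer conditions (Jeffery-type sp–sp3 coupling): the copper acetylide attacks the unhindered primary allylic carbon by SN2, the 3'E alkene is kept, and the mild carbonate base tolerates the free tertiary alcohol and the aryl pivalate.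

Step 10
Reactants: 16 (2S)-2-[(3E,8S)-8-hydroxy-4,8,12-trimethyltrideca-3,11-dien-6-yn-1-yl]-2,8-dimethyl-2H-chromen-6-yl 2,2-dimethylpropanoate
Product: 17 (2S)-2-[(3E,6E,8S)-8-hydroxy-4,8,12-trimethyltrideca-3,6,11-trien-1-yl]-2,8-dimethyl-2H-chromen-6-ol
Conditions: NaAlH2(OCH2CH2OCH3)2 (Red-Al, 5 equiv), THF, 0 °C to rt, Ar; then degassed H2O
Reagents that add atoms: none
Why: Hydroxyl-directed anti-hydroalumination of the propargylic alcohol followed by protonolysis gives only the 6'E allylic alcohol, and the aryl pivalate is cleaved reductively in the same pot; isolated and styrenic alkenes are not reduced and neither stereocenter is touched.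

**Compound list**

1 | 2-methylphenol (o-cresol) | Cc1ccccc1O | starting material
2 | (2E)-1-bromo-3,7-dimethylocta-2,6-diene (geranyl bromide) | CC(C)=CCC/C(C)=C/CBr | starting material
3 | sodium 2-methylphenolate | Cc1ccccc1[O-].[Na+] | intermediate (not isolated)
4 | 2-[(2E)-3,7-dimethylocta-2,6-dien-1-yl]-6-methylphenol | CC(C)=CCC/C(C)=C/Cc1cccc(C)c1O | intermediate
5 | 2-[(2E)-3,7-dimethylocta-2,6-dien-1-yl]-6-methylcyclohexa-2,5-diene-1,4-dione | CC(C)=CCC/C(C)=C/CC1=CC(=O)C=C(C)C1=O | intermediate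
6 | (2Z)-2-[(2E)-3,7-dimethylocta-2,6-dien-1-ylidene]-4-hydroxy-6-methylcyclohexa-3,5-dien-1-one | CC(C)=CCC/C(C)=C/C=C1/C=C(O)C=C(C)C1=O | intermediate (not isolated)
7 | (2S)-2,8-dimethyl-2-(4-methylpent-3-en-1-yl)-2H-chromen-6-ol | CC(C)=CCC[C@@]1(C)C=Cc2cc(O)cc(C)c2O1 | intermediate (not isolated)
8 | (2S)-2,8-dimethyl-2-(4-methylpent-3-en-1-yl)-2H-chromen-6-yl 2,2-dimethylpropanoate | CC(C)=CCC[C@@]1(C)C=Cc2cc(OC(=O)C(C)(C)C)cc(C)c2O1 | intermediate
9 | (2S)-2-[(3E)-5-hydroxy-4-methylpent-3-en-1-yl]-2,8-dimethyl-2H-chromen-6-yl 2,2-dimethylpropanoate | OC/C(C)=C/CC[C@@]1(C)C=Cc2cc(OC(=O)C(C)(C)C)cc(C)c2O1 | intermediate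
10 | (2S)-2-[(3E)-5-bromo-4-methylpent-3-en-1-yl]-2,8-dimethyl-2H-chromen-6-yl 2,2-dimethylpropanoate | BrC/C(C)=C/CC[C@@]1(C)C=Cc2cc(OC(=O)C(C)(C)C)cc(C)c2O1 | intermediate
11 | (2E)-3,7-dimethylocta-2,6-dien-1-ol (geraniol) | CC(C)=CCC/C(C)=C/CO | starting material
12 | [(2S,3S)-3-methyl-3-(4-methylpent-3-en-1-yl)oxiran-2-yl]methanol | OC[C@@H]1O[C@@]1(C)CCC=C(C)C | intermediate
13 | (2S,3R)-3-(chloromethyl)-2-methyl-2-(4-methylpent-3-en-1-yl)oxirane | ClC[C@@H]1O[C@@]1(C)CCC=C(C)C | intermediate
14 | dilithium (3S)-3,7-dimethyl-3-oxidooct-6-en-1-yn-1-ide | [Li+].[Li+].[C-]#C[C@@](C)([O-])CCC=C(C)C | intermediate (not isolated)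
15 | (3S)-3,7-dimethyloct-6-en-1-yn-3-ol | C#C[C@@](C)(O)CCC=C(C)C | intermediate
16 | (2S)-2-[(3E,8S)-8-hydroxy-4,8,12-trimethyltrideca-3,11-dien-6-yn-1-yl]-2,8-dimethyl-2H-chromen-6-yl 2,2-dimethylpropanoate | CC(C)=CCC[C@](C)(O)C#CC/C(C)=C/CC[C@@]1(C)C=Cc2cc(OC(=O)C(C)(C)C)cc(C)c2O1 | intermediate
17 | (2S)-2-[(3E,6E,8S)-8-hydroxy-4,8,12-trimethyltrideca-3,6,11-trien-1-yl]-2,8-dimethyl-2H-chromen-6-ol | CC(C)=CCC[C@](C)(O)/C=C/C/C(C)=C/CC[C@@]1(C)C=Cc2cc(O)cc(C)c2O1 | target

**Totals and risks**

Total step count: 10. Longest linear sequence: 7 steps (1, 2, 3, 4, 5, 9, 10) from o-cresol; the alkynol branch is 3 steps (6–8) before the coupling.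

Steps most likely to fail:

- **Step 3** (proposed new method; risk of low enantioselectivity or no turnover). The fallback uses known chemistry, sets out from 5 and comes back to the route at 8. Quinone 5 is heated in pyridine at reflux, the established racemic prenylquinone-to-chromenol isomerization, to give racemic 2,8-dimethyl-2-(4-methylpent-3-en-1-yl)-2H-chromen-6-ol F1. This is pivaloylated (PivCl, Et3N, DMAP) to racemic 2,8-dimethyl-2-(4-methylpent-3-en-1-yl)-2H-chromen-6-yl 2,2-dimethylpropanoate F2. Preparative chromatography on a chiral polysaccharide phase then gives 8 and the unwanted (2R)-2,8-dimethyl-2-(4-methylpent-3-en-1-yl)-2H-chromen-6-yl 2,2-dimethylpropanoate F3.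

- **Step 4** (risk of low conversion, over-oxidation to the enal, or damage to the chromene). The fallback sets out from 8 and comes back at 9. Cross-metathesis of the prenyl terminus of 8 with methacrolein (second-generation Hoveyda–Grubbs catalyst, C31H38Cl2N2ORu, CH2Cl2, 40 °C) gives (2S)-2,8-dimethyl-2-[(3E)-4-methyl-5-oxopent-3-en-1-yl]-2H-chromen-6-yl 2,2-dimethylpropanoate F4. Luche reduction (NaBH4, CeCl3·7H2O, MeOH, −20 °C) then gives 9.

- **Step 9** (risk of SN2' attack giving the branched 1,4-enyne, or loss of the aryl ester under carbonate). The fallback sets out from 15 and 10 and comes back at 17, bypassing 16 and step 10. Hydrostannation of 15 (Bu3SnH, PdCl2(PPh3)2, THF, 0 °C) gives (1E,3S)-3,7-dimethyl-1-(tributylstannyl)octa-1,6-dien-3-ol F5. Stille allyl–vinyl coupling of F5 with 10 (Pd2(dba)3, AsPh3, THF, 50 °C) gives (2S)-2-[(3E,6E,8S)-8-hydroxy-4,8,12-trimethyltrideca-3,6,11-trien-1-yl]-2,8-dimethyl-2H-chromen-6-yl 2,2-dimethylpropanoate F6, with the 6'E alkene set by the syn hydrometalation. Methanolysis (K2CO3, MeOH, rt, Ar) then gives 17.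

**Further compounds**

F1 | step 3 | racemic 2,8-dimethyl-2-(4-methylpent-3-en-1-yl)-2H-chromen-6-ol | CC(C)=CCCC1(C)C=Cc2cc(O)cc(C)c2O1
F2 | step 3 | racemic 2,8-dimethyl-2-(4-methylpent-3-en-1-yl)-2H-chromen-6-yl 2,2-dimethylpropanoate | CC(C)=CCCC1(C)C=Cc2cc(OC(=O)C(C)(C)C)cc(C)c2O1
F3 | step 3 | (2R)-2,8-dimethyl-2-(4-methylpent-3-en-1-yl)-2H-chromen-6-yl 2,2-dimethylpropanoate | CC(C)=CCC[C@]1(C)C=Cc2cc(OC(=O)C(C)(C)C)cc(C)c2O1
F4 | step 4 | (2S)-2,8-dimethyl-2-[(3E)-4-methyl-5-oxopent-3-en-1-yl]-2H-chromen-6-yl 2,2-dimethylpropanoate | O=C/C(C)=C/CC[C@@]1(C)C=Cc2cc(OC(=O)C(C)(C)C)cc(C)c2O1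
F5 | step 9 | (1E,3S)-3,7-dimethyl-1-(tributylstannyl)octa-1,6-dien-3-ol | CCCC[Sn](CCCC)(CCCC)/C=C/[C@@](C)(O)CCC=C(C)C
F6 | step 9 | (2S)-2-[(3E,6E,8S)-8-hydroxy-4,8,12-trimethyltrideca-3,6,11-trien-1-yl]-2,8-dimethyl-2H-chromen-6-yl 2,2-dimethylpropanoate | CC(C)=CCC[C@](C)(O)/C=C/C/C(C)=C/CC[C@@]1(C)C=Cc2cc(OC(=O)C(C)(C)C)cc(C)c2O1
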